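Between 5.00 h and 8.00 h the grey flask gained 7.9 percentage points of left-handed product, but between 40.0 h and 60.0 h, a longer stretch, it gained less, 3.1 points. Is this flask slowing, or has it stopped?

| flask | left-handed substrate | right-handed substrate | reagent | free catalyst | impurity | temperature | remark | time |
|---|---|---|---|---|---|---|---|---|
| grey | 0.014 M | 0.014 M | 0.042 M | 0.28 mM | 0.17 mM | 35 °C | the very flask that is asked about, followed so far |  |
| flask | 0.014 M | 0.014 M | 0.0420 M | 0.28 mM | 0.17 mM | 35 °C |  | 3.0 d |

- grey (time / h: left-handed product / %, left-handed substrate / %): 5.00: 27.3, 33.4; 8.00: 35.2, 25.5; 10.0: 41.2, 24.0; 15.0: 46.7, 20.5; 25.0: 53.8, 14.8; 40.0: 56.5, 14.1; 60.0: 59.6, 14.2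

(scatter of a reading: 1 percentage point)

- free catalyst is single-handed; left-handed substrate and right-handed substrate are mirror images of each other, charged as a racemate, each of them at the stated concentration
- what is taken out of left-handed product is counted as made
- the numbers in the tables scatter by 1 percentage point (one standard deviation)
- on the list of suspects stand: free catalyst + right-handed substrate <-> catalyst intermediate B; free catalyst + impurity -> spent catalyst A; reagent + catalyst intermediate B -> free catalyst + right-handed product; reagent + free catalyst -> spent catalyst B; left-handed substrate <-> right-handed substrate; free catalyst + left-handed substrate <-> catalyst intermediate A; reagent + catalyst intermediate A -> free catalyst + left-handed product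
- additions bring no volume worth counting
- the earlier runs do not show what temperature does; that part of a forecast is a guess

- summer: at 3.0 d raise the temperature by 15 K, then wait 6.0 d
- noon: at 3.0 d add reagent, 50.0% of the amount charged, then wait 6.0 d
- midnight: change nothing and wait 6.0 d more
- dusk: at 3.0 d add free catalyst, 50.0% of the amount charged, then wait 6.0 d
- winter: at 3.0 d take out 90% of the left-handed product then present, then wait 6.0 d

* left-handed product, in percent of the left-handed substrate and right-handed substrate together first charged, at 3.0 d
* the option that brings most further left-handed product ("none" if no option brings more than 2 percentage points) (summer / noon / midnight / dusk / winter / none)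
* left-handed product present, with what was taken out counted in, in percent of the left-handed substrate and right-handed substrate together first charged, after noon
* left-handed product present, with what was taken out counted in, in percent of the left-handed substrate and right-handed substrate together first charged, after dusk

Two chemists argue at the board. Both read the same balance: left-handed product stands above half of the charge, so the substrates interconvert, and both take them as equal. Of the product made in the grey flask by 60.0 h, the readings put 83.2% as left-handed.

The first chemist says a catalyst returns from its round, so the substrates fall pseudo-first-order. The 5.00 h reading gives her 0.0807 h⁻¹, hence 0.300% of both substrates together at 3.0 d and 83.0% left-handed product.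

The second chemist points to left-handed substrate at 14.1% and then 14.2%, flat within the scatter, with about 0.0220 M of reagent still present, so she counts catalyst instead. Impurity, at c(impurity) = 0.17 mM, is less than c(free catalyst) = 0.28 mM, which, taken one for one, leaves 0.110 mM for reagent to destroy.

Her rule, at one temperature and with the two substrates kept equal, is this: the logarithmic loss of substrate per hour goes with live catalyst and reagent, and so does the loss of live catalyst to reagent. Divide one rate by the other and both time and reagent drop out. What stays is the exposure per catalyst, the fall in ln(substrate) for each amount of catalyst destroyed by reagent. The grey readings at 60.0 h show 1.26 spent, so she reads 11.4 mM⁻¹.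

My own reckoning follows her. Waiting, heat, reagent and removal add no catalyst, but dusk adds 0.140 mM. If the impurity is used up, that buys an exposure of 1.60, and so 19 points more left-handed product.

The forecast takes the second side, “Fresh catalyst does work”, with 60.3% at 3.0 d (range 58.8% to 62%), dusk as best option, 60.8% after noon and 76% after dusk, a gain of 16 points, smaller than mine.

The flask gives 58.1% at 3.0 d, 58.3% after noon and 76.3% after dusk. The best option is dusk, which brings 18 points against my 19 points.

    free catalyst + right-handed substrate ⇌ catalyst intermediate B (K = 31.0 M⁻¹, k = 3.80 × 10⁵ M⁻¹ h⁻¹, Ea = 37.0 kJ mol⁻¹, ΔH = 32.0 kJ mol⁻¹)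
    free catalyst + impurity → spent catalyst A (k = 1.20 × 10⁶ M⁻¹ h⁻¹, Ea = 50.0 kJ mol⁻¹)
    reagent + catalyst intermediate B → free catalyst + right-handed product (k = 600 M⁻¹ h⁻¹, Ea = 41.0 kJ mol⁻¹)
    reagent + free catalyst → spent catalyst B (k = 4.10 M⁻¹ h⁻¹, Ea = 80.0 kJ mol⁻¹)
    left-handed substrate ⇌ right-handed substrate (k = 0.720 h⁻¹, Ea = 95.0 kJ mol⁻¹)
    free catalyst + left-handed substrate ⇌ catalyst intermediate A (K = 53.0 M⁻¹, k = 38000 M⁻¹ h⁻¹, Ea = 36.0 kJ mol⁻¹, ΔH = −1.00 kJ mol⁻¹)
    reagent + catalyst intermediate A → free catalyst + left-handed product (k = 1600 M⁻¹ h⁻¹, Ea = 55.0 kJ mol⁻¹)
    (constants at 35 °C)

The first chemist's picture of substrate used up holds for the neighbour charged with 0.0011 M of free catalyst: the exposure per catalyst promises 10.6 there, and that neighbour ends with left-handed substrate at 0% and left-handed product at 74.1%. This flask, at 72.0 h, holds 7.24 × 10⁻⁴ mM of free catalyst and both intermediates together, which is an exposure of 0.00828, worth 0.19 points of left-handed product. Waiting brings 0.2 points. At 720 h this flask shows 58.3% of left-handed product, with free catalyst at 0% and left-handed substrate still at 13.7%.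

The earlier runs and the new flask were computed with constants of no real substance, noise included.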